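The number I reckoned with for the flask was 5.65, its solid margin: the J charged divided by the J that the gamma run had consumed by 12 h, counting one J per product.

| flask | G | Z | J | E | remark | time |
|---|---|---|---|---|---|---|
| gamma | 0.80 M | 0.80 M | 0.80 M | 2.3 mM | run made earlier |  |
| flask | 0.80 M | 0.80 M | 1.60 M | 2.3 mM |  | 12 h |

gamma run (percent of the G and Z together charged)

| time / h | X / % | D / % | G / % |
|---|---|---|---|
| 0.667 | 3.0 | 1.0 | 48.3 |
| 2.00 | 0.9 | 0.5 | 50.0 |
| 3.00 | 2.0 | 0 | 47.8 |
| 5.00 | 6.2 | 1.9 | 46.8 |
| 8.00 | 6.9 | 2.1 | 43.6 |
| 10.0 | 9.3 | 4.3 | 41.1 |
| 12.0 | 11.0 | 6.7 | 37.2 |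

(scatter of a reading: 1 percentage point)

- E is single-handed; G and Z are mirror images of each other, charged as a racemate, each of them at the stated concentration
- given per volume of solution although it is solid: J
- at the start none of J is in solution
- an excess is below zero if the other one leads

- excess of X over D in the product at 15 min
- excess of X over D in the product at 12 h
- part of the G and Z charged together that has reacted at 12 h

1. At 12.0 h the gamma run held 11.0% X and 6.7% D, so by my count, which rests on these readings, it had consumed 0.283 M of its 0.80 M of J, a margin of 2.82.

2. That margin was greater than one, so I expected solid to have stood to the end of the gamma run, unless more than 0.517 M lay dissolved and unreacted.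

3. I assumed that solid, while present, dissolves at a pace independent of its amount. The flask should therefore repeat the gamma run: 17.7% reacted and an excess of 24.3% at 12 h, and early on the 50.0% read at 0.667 h.

4. One number was not enough. The margin tells me whether the amount of solid matters, but the excesses are copied readings, and they are loose: the reading at 10.0 h gives 36.8%.

The forecast gave an excess of 55% at 15 min, and an excess of 17% with 27% reacted at 12 h, assuming that “doubling the solid roughly doubles dissolved J”, where I had assumed a pace independent of the amount of solid.

The flask gave an excess of 47.6% at 15 min, then an excess of 33.4% and 16.3% reacted at 12 h. At that time 80.7% of its J charge remained solid, against the 82.3% that the margin leaves, which counts products but not dissolved reagent.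

    L → Q (k = 3.90 × 10⁻⁴ min⁻¹)
    L + E + G → E + X (k = 5.10 M⁻² min⁻¹)
    L + E + Z → E + D (k = 1.80 M⁻² min⁻¹)
    J ⇌ L, rate k4*(cs4 - [L]) while solid is left; crystals form when [L] > cs4 (solubility = 0.300 M, k = 0.00160 min⁻¹)
    X ⇌ D (k = 4.40 × 10⁻⁴ min⁻¹)

In the neighbour flask with 0.40 M of J, the margin is 1.41, still greater than one, and it leaves 29.1% of the charge. The computed neighbour holds 22.8% of its J as solid at 12 h, with 16.3% reacted and an excess of 33.4%.

The data were generated by integration with constants of no real substance.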